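**Strategy.** The route rests on cutting the C5–C6 bond of ring A (C1, C9, C5, C6, C7, C8). This turns the bicyclo[3.3.1]nonane into a cis-fused hydrindane whose cyclopentane (C9, C1, C8, C7, C6) already carries the contiguous stereocentres C1, C8 and C7. The key step exploits exactly this: a hypervalent iodine oxidation of the enolised C2–C3–C4 diketone moves C6 from the C9 carbinol to C5 and so creates, in one operation, the C5–C6 bond, the C9 ketone, bridgehead C5 and six-membered ring A. Its substrate is hydroxy-hydrindanedione 16, assembled by diketene annulation of a fully substituted cyclopentanone enolate.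

Key step: step 7

Conventions: prenyl = 3-methylbut-2-enyl; homoprenyl = 4-methylpent-3-enyl; geranyl = (2E)-3,7-dimethylocta-2,6-dienyl; C1–C9 are the core atoms of the target.

Assumption: in step 3 the (1R,2R)-ligand is taken to give the (5R)-product; the sense of induction on this enolate class is not secure, so the mirror-image ligand is used if a pilot run shows the opposite sense.

Step 1
Reactants: 1 cyclopentane-1,3-dione; 2 prenyl bromide (1-bromo-3-methylbut-2-ene)
Product: 3 2-prenylcyclopentane-1,3-dione
Conditions: KOH, H2O, 0 °C → rt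
Reagents that add atoms: none
Why: C-alkylation of the cyclic 1,3-diketone enolate with an allylic bromide, for which water as solvent solvates the enolate oxygens and so favours attack through carbon.

Step 2
Reactants: 3 2-prenylcyclopentane-1,3-dione
Product: 4 3-ethoxy-2-prenylcyclopent-2-en-1-one
Conditions: Et2SO4, K2CO3, acetone, reflux
Reagents that add atoms: diethyl sulfate, CCOS(=O)(=O)OCC
Why: O-alkylation of the symmetrical diketonate with a hard electrophile gives the vinylogous ester without a regiochemical question, and the basic medium avoids acid-induced cyclisation of the prenyl group onto the enol oxygen.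

Step 3
Reactants: 4 3-ethoxy-2-prenylcyclopent-2-en-1-one; 5 geranyl acetate
Product: 7 (5R)-3-ethoxy-5-geranyl-2-prenylcyclopent-2-en-1-one, via lithium dienolate 6 (not isolated)
Conditions: LiN(iPr)2, THF, −78 °C; then 5, [Pd(C3H5)Cl]2 (2.5 mol %), (1R,2R)-N,N′-bis[2-(diphenylphosphanyl)benzoyl]cyclohexane-1,2-diamine (7.5 mol %), −78 → −30 °C
Reagents that add atoms: none
Why: Tsuji–Trost asymmetric allylic alkylation of the kinetic α′-lithium dienolate, in which zerovalent palladium ionises geranyl acetate to a syn-π-allyl complex that is attacked at its unhindered primary terminus with retention of the E-olefin, while the chiral ligand pocket selects the enolate face and so sets C7 of the target as (5R).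

Step 4
Reactants: 7 (5R)-3-ethoxy-5-geranyl-2-prenylcyclopent-2-en-1-one
Product: 9 (4R)-4-geranyl-3-methyl-2-prenylcyclopent-2-en-1-one, via tertiary carbinol 8 (not isolated)
Conditions: MeLi, CeCl3, THF, −78 °C; then 1 M HCl, 0 °C → rt
Reagents that add atoms: methyllithium, [Li]C; water, O
Why: Stork–Danheiser alkylative carbonyl transposition, in which the weakly basic organocerium reagent adds 1,2 without enolising the α′ stereocentre and dilute acid hydrolyses the enol ether and eliminates the tertiary hydroxyl, so the geranyl-bearing carbon passes unchanged into C4 of the enone.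

Step 5
Reactants: 9 (4R)-4-geranyl-3-methyl-2-prenylcyclopent-2-en-1-one; 10 5-bromo-2-methylpent-2-ene
Product: 12 trimethyl{[(3S,4R)-4-geranyl-3-methyl-3-homoprenyl-2-prenylcyclopent-1-en-1-yl]oxy}silane, via Grignard reagent 11 (not isolated)
Conditions: 10, Mg, THF, rt; then 9, CuBr·SMe2 (20 mol %), Me3SiCl, HMPA, THF, −78 → −40 °C; Et3N
Reagents that add atoms: chlorotrimethylsilane, C[Si](C)(C)Cl
Why: Chlorosilane-accelerated copper-catalysed conjugate addition of the Grignard reagent, which makes the hindered tetrasubstituted enone react, delivers the homoprenyl group anti to the neighbouring geranyl group (quaternary C8 with methyl cis to geranyl) and traps the enolate regiospecifically across C1–C9 as its silyl ether.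

Step 6
Reactants: 12 silyl enol ether from step 5; 13 diketene
Product: 16 (2R,3S,3aS,7aR)-2-geranyl-7a-hydroxy-3-methyl-3-homoprenyl-3a-prenylhexahydro-1H-indene-4,6(5H,7H)-dione, via lithium enolate 14 (not isolated), via acetoacetyl ketone enolate 15 (not isolated)
Conditions: MeLi (1.0 equiv), THF, 0 °C → rt; then 13, −78 → −20 °C; AcOH
Reagents that add atoms: none
Why: Diketene annulation, in which methyllithium releases the regiodefined lithium enolate, diketene C-acylates it on the face anti to the pseudoaxial C8 methyl and the C7 geranyl group (setting C1), and the methyl ketone enolate unmasked by ring opening closes the six-membered ring by intramolecular aldol addition to the C9 ketone, a closure that can only give the cis-fused carbinol (setting C9).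

Step 7
Reactants: 16 cis-fused hydroxy-hydrindanedione
Product: 18 (1R,5S,7R,8S)-7-geranyl-4-hydroxy-8-methyl-8-homoprenyl-1-prenylbicyclo[3.3.1]non-3-ene-2,9-dione, via C3 phenyliodonium ylide 17 (not isolated)
Conditions: PhI(OAc)2, KOH, MeOH, −10 → 0 °C; then dilute HCl
Reagents that add atoms: none
Why: KOH and PhI(OAc)2 convert the diketone into its C3 phenyliodonium ylide 17, and in the tautomer that is enolised from C4 towards C5 and carries the iodane on sp3 C3, the C9 alkoxide pushes the C9–C6 bond onto C5 while the C5=C4 electrons shift to C4=C3 and iodobenzene leaves, which forms the C5–C6 bond and the C9 ketone in one event. This is a vinylogous semipinacol (oxidative 1,2-alkyl shift) of the kind established for hypervalent-iodine ring enlargement of diketene-annulated cyclopentanones to bicyclo[3.3.1]nonane-2,4,9-triones. Ring A (C1, C9, C5, C6, C7, C8) is not closed by a cyclisation but arises by enlargement of the five-membered ring through a suprafacial shift of C6, so no exo or endo mode applies. The new bridgehead C5 is fixed by the cis ring fusion, because C6 can only reach the face of C5 on which it already lies, and C1, C7 and C8 are not touched. The step needs C6 and not C1 to migrate and needs oxidation at the diketone and not at the four trisubstituted olefins: the C9–C6 bond is exocyclic to the dione ring and can align with the p orbital at C5 whereas the C9–C1 bond lies in the ring plane, and the diketonate is by far the most nucleophilic site towards the iodine reagent.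

Step 8
Reactants: 18 bicyclic trione enol
Product: 19 2-O-methyl enol ether of 18 (methoxy at C2 and enone carbonyl at C4)
Conditions: HC(OMe)3, p-TsOH (cat.), MeOH, 50 °C
Reagents that add atoms: trimethyl orthoformate, COC(OC)OC
Why: Acid-catalysed enol ether formation with the orthoformate as water scavenger is reversible, so the two vinylogous esters equilibrate and the isomer whose carbonyl (C4) flanks the C5–H bridgehead is separated while the other is returned to the same conditions; no stereocentre is involved.

Step 9
Reactants: 19 2-O-methyl enol ether; 2 prenyl bromide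
Product: 21 C5-prenylated enol ether (1,5-diprenyl), via C5 bridgehead lithium compound 20 (not isolated)
Conditions: LiN(iPr)2, THF, −78 °C; then 2, −78 → 0 °C
Reagents that add atoms: none
Why: Bridgehead lithiation removes C5–H, which is flanked by the C4 and C9 carbonyl groups, in preference to the vinylic C3–H, and the pyramidal bridgehead carbanion cannot invert within the bicycle, so alkylation by prenyl bromide occurs with retention.

Step 10
Reactants: 22 3-hydroxybenzoic acid
Product: 23 tert-butyldimethylsilyl 3-[(tert-butyldimethylsilyl)oxy]benzoate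
Conditions: tBuMe2SiCl (2.2 equiv), imidazole, DMF, rt
Reagents that add atoms: tert-butyl(chloro)dimethylsilane, CC(C)(C)[Si](C)(C)Cl
Why: Imidazole-promoted silylation converts both the phenol and the carboxylic acid into silyl derivatives, which protects the phenol and prepares the carboxyl group for direct conversion into the acid chloride.

Step 11
Reactants: 23 bis-silylated 3-hydroxybenzoic acid
Product: 24 3-[(tert-butyldimethylsilyl)oxy]benzoyl chloride
Conditions: (COCl)2, DMF (cat.), CH2Cl2, 0 °C → rt
Reagents that add atoms: oxalyl chloride, ClC(=O)C(Cl)=O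
Why: Chloroiminium activation by oxalyl chloride and catalytic DMF turns a silyl ester directly into the acid chloride under neutral conditions, releasing the silyl chloride and leaving the aryl silyl ether intact.

Step 12
Reactants: 21 C5-prenylated enol ether; 24 3-[(tert-butyldimethylsilyl)oxy]benzoyl chloride
Product: 26 3-[3-(tert-butyldimethylsilyloxy)benzoyl] derivative of 21, via C3 vinyllithium 25 (not isolated)
Conditions: lithium 2,2,6,6-tetramethylpiperidide, THF, −78 °C; then 24, −78 → −40 °C
Reagents that add atoms: none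
Why: Vinylic lithiation at C3, between the C4 carbonyl and the C2 methoxy group, by the hindered amide base is followed by acylation of the vinyllithium with the acid chloride; both bridgeheads are quaternary by now, so no other deprotonation competes and no stereocentre is at risk.

Step 13
Reactants: 26 protected target
Product: 27 (1S,5S,7R,8S)-7-geranyl-4-hydroxy-3-(3-hydroxybenzoyl)-8-methyl-8-homoprenyl-1,5-diprenylbicyclo[3.3.1]non-3-ene-2,9-dione (CNP0285073.1)
Conditions: LiOH, dioxane/H2O, 90 °C; then 1 M HCl
Reagents that add atoms: lithium hydroxide, [Li+].[OH-]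
Why: Saponification of the vinylogous methyl ester by hydroxide addition–elimination at C2, eased by the C3 aroyl group, runs together with hydroxide cleavage of the aryl silyl ether and releases the enolised triketone and the phenol without touching a stereocentre.

**Compound list**

1 | cyclopentane-1,3-dione | O=C1CCC(=O)C1 | starting material
2 | prenyl bromide (1-bromo-3-methylbut-2-ene) | CC(C)=CCBr | starting material
3 | 2-prenylcyclopentane-1,3-dione | CC(C)=CCC1C(=O)CCC1=O | intermediate
4 | 3-ethoxy-2-prenylcyclopent-2-en-1-one | CCOC1=C(CC=C(C)C)C(=O)CC1 | intermediate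
5 | geranyl acetate | CC(C)=CCC/C(C)=C/COC(C)=O | starting material
6 | kinetic lithium α′-dienolate of 4 (formed in the flask) | [Li]OC1=CCC(OCC)=C1CC=C(C)C | intermediate
7 | (5R)-3-ethoxy-5-geranyl-2-prenylcyclopent-2-en-1-one | CC(C)=CCC/C(C)=C/C[C@@H]1CC(OCC)=C(CC=C(C)C)C1=O | intermediate
8 | (5R)-3-ethoxy-5-geranyl-1-methyl-2-prenylcyclopent-2-en-1-ol (carbinol epimers; lithium alkoxide in the flask) | CC(C)=CCC/C(C)=C/C[C@@H]1CC(OCC)=C(CC=C(C)C)C1(C)O | intermediate
9 | (4R)-4-geranyl-3-methyl-2-prenylcyclopent-2-en-1-one | CC(C)=CCC/C(C)=C/C[C@@H]1CC(=O)C(CC=C(C)C)=C1C | intermediate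
10 | 5-bromo-2-methylpent-2-ene (homoprenyl bromide) | CC(C)=CCCBr | starting material
11 | (4-methylpent-3-enyl)magnesium bromide (formed in the flask) | CC(C)=CCC[Mg]Br | intermediate
12 | trimethyl{[(3S,4R)-4-geranyl-3-methyl-3-homoprenyl-2-prenylcyclopent-1-en-1-yl]oxy}silane (methyl cis, homoprenyl trans to geranyl) | CC(C)=CCC/C(C)=C/C[C@@H]1CC(O[Si](C)(C)C)=C(CC=C(C)C)[C@@]1(C)CCC=C(C)C | intermediate
13 | diketene (4-methylideneoxetan-2-one) | C=C1CC(=O)O1 | starting material
14 | lithium (3S,4R)-4-geranyl-3-methyl-3-homoprenyl-2-prenylcyclopent-1-en-1-olate (formed in the flask) | CC(C)=CCC/C(C)=C/C[C@@H]1CC(O[Li])=C(CC=C(C)C)[C@@]1(C)CCC=C(C)C | intermediate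
15 | terminal lithium enolate of the 2-acetoacetyl-2-prenylcyclopentanone (acyl group trans to C8 methyl; formed in the flask) | CC(C)=CCC/C(C)=C/C[C@@H]1CC(=O)[C@@](CC=C(C)C)(C(=O)CC(O[Li])=C)[C@@]1(C)CCC=C(C)C | intermediate
16 | (2R,3S,3aS,7aR)-2-geranyl-7a-hydroxy-3-methyl-3-homoprenyl-3a-prenylhexahydro-1H-indene-4,6(5H,7H)-dione (cis-fused; hydroxyl and 3a-prenyl on the same face) | CC(C)=CCC/C(C)=C/C[C@@H]1C[C@@]2(O)CC(=O)CC(=O)[C@@]2(CC=C(C)C)[C@@]1(C)CCC=C(C)C | intermediate
17 | C3 phenyliodonium ylide of 16 (formed in the flask) | CC(C)=CCC/C(C)=C/C[C@@H]1C[C@@]2(O)CC(=O)[C-]([I+]c3ccccc3)C(=O)[C@@]2(CC=C(C)C)[C@@]1(C)CCC=C(C)C | intermediate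
18 | (1R,5S,7R,8S)-7-geranyl-4-hydroxy-8-methyl-8-homoprenyl-1-prenylbicyclo[3.3.1]non-3-ene-2,9-dione | CC(C)=CCC/C(C)=C/C[C@@H]1C[C@@H]2C(=O)[C@@](CC=C(C)C)(C(=O)C=C2O)[C@@]1(C)CCC=C(C)C | intermediate
19 | 2-O-methyl enol ether of 18 (methoxy at C2, carbonyl at C4; stereocentres as in 18) | CC(C)=CCC/C(C)=C/C[C@@H]1C[C@@H]2C(=O)[C@@](CC=C(C)C)(C(OC)=CC2=O)[C@@]1(C)CCC=C(C)C | intermediate
20 | C5 bridgehead lithium derivative of 19 (formed in the flask) | CC(C)=CCC/C(C)=C/C[C@@H]1C[C@]2([Li])C(=O)[C@@](CC=C(C)C)(C(OC)=CC2=O)[C@@]1(C)CCC=C(C)C | intermediate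
21 | C5-prenylated 19 (1,5-diprenyl; bridgeheads, C7 and C8 as in the target) | CC(C)=CCC/C(C)=C/C[C@@H]1C[C@]2(CC=C(C)C)C(=O)[C@@](CC=C(C)C)(C(OC)=CC2=O)[C@@]1(C)CCC=C(C)C | intermediate
22 | 3-hydroxybenzoic acid | OC(=O)c1cccc(O)c1 | starting material
23 | tert-butyldimethylsilyl 3-[(tert-butyldimethylsilyl)oxy]benzoate | CC(C)(C)[Si](C)(C)OC(=O)c1cccc(O[Si](C)(C)C(C)(C)C)c1 | intermediate
24 | 3-[(tert-butyldimethylsilyl)oxy]benzoyl chloride | CC(C)(C)[Si](C)(C)Oc1cccc(C(Cl)=O)c1 | intermediate
25 | C3 vinyllithium derivative of 21 (formed in the flask) | CC(C)=CCC/C(C)=C/C[C@@H]1C[C@]2(CC=C(C)C)C(=O)[C@@](CC=C(C)C)(C(OC)=C([Li])C2=O)[C@@]1(C)CCC=C(C)C | intermediate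
26 | 3-[3-(tert-butyldimethylsilyloxy)benzoyl] derivative of 21 (O-methyl, O-silyl protected target) | CC(C)=CCC/C(C)=C/C[C@@H]1C[C@]2(CC=C(C)C)C(=O)[C@@](CC=C(C)C)(C(OC)=C(C(=O)c3cccc(O[Si](C)(C)C(C)(C)C)c3)C2=O)[C@@]1(C)CCC=C(C)C | intermediate
27 | (1S,5S,7R,8S)-7-geranyl-4-hydroxy-3-(3-hydroxybenzoyl)-8-methyl-8-homoprenyl-1,5-diprenylbicyclo[3.3.1]non-3-ene-2,9-dione (CNP0285073.1) | CC(C)=CCC/C(C)=C/C[C@@H]1C[C@]2(CC=C(C)C)C(=O)[C@@](CC=C(C)C)(C(=O)C(C(=O)c3cccc(O)c3)=C2O)[C@@]1(C)CCC=C(C)C | target

**Step count.** Total: 13 steps. Longest linear sequence: 11 steps (steps 1–9, 12 and 13; steps 10 and 11 form the acid chloride branch).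

**Steps most likely to fail**

1. Step 7 (key step). The migrating carbon is a primary CH2, a poorer migrating group than a quaternary carbon. The iodonium ylide may therefore be intercepted by methoxide at C3, or the β-hydroxy ketone may open by retro-aldol cleavage before the shift takes place. Fallback: ring A is built first and the dione bridge last. Setting out from 12, desilylation (K2CO3, MeOH) gives (3S,4R)-4-geranyl-3-methyl-3-homoprenyl-2-prenylcyclopentan-1-one F1 as C2 epimers. One-carbon ring enlargement with Me3SiCHN2 and BF3·OEt2 (Tiffeneau–Demjanov-type insertion with migration of the less substituted α-carbon, protodesilylation on work-up) gives (3S,4S)-4-geranyl-3-methyl-3-homoprenyl-2-prenylcyclohexan-1-one F2. Kinetic enolisation on the methylene side (LiN(iPr)2, Me3SiCl, THF, −78 °C) gives trimethyl{[(4R,5S)-4-geranyl-5-methyl-5-homoprenyl-6-prenylcyclohex-1-en-1-yl]oxy}silane F3. Effenberger annulation (malonyl dichloride, CH2Cl2, −20 °C; then KOH, BnEt3NCl, H2O) bridges C1 and C5 on the chair that keeps geranyl equatorial and comes back to the route at 18.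

2. Step 3. Enantiomeric purity may be eroded by proton exchange between 7 and unreacted enolate. The enolate may also attack the tertiary allyl terminus, or the π-geranyl complex may lose a β-hydrogen to give a diene. Fallback: catalytic induction is given up. Setting out from 4, the lithium dienolate (LiN(iPr)2, THF, −78 °C) is alkylated with geranyl bromide without palladium (Stork–Danheiser alkylation) to racemic 3-ethoxy-5-geranyl-2-prenylcyclopent-2-en-1-one F4. The enantiomers are separated by preparative chromatography on amylose tris(3,5-dimethylphenylcarbamate), and the (5R)-enantiomer is 7.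

3. Step 5. The β-carbon of the tetrasubstituted enone is shielded by the C2 prenyl and C4 geranyl groups, so conjugate addition may stall and leave only enolisation or 1,2-addition. Fallback: C1 prenylation and conjugate addition change places. Setting out from 1, etherification (EtOH, p-TsOH, toluene, reflux with water removal) gives 3-ethoxycyclopent-2-en-1-one F5. Geranylation as in step 3 gives (5R)-3-ethoxy-5-geranylcyclopent-2-en-1-one F6. MeLi/CeCl3 followed by 1 M HCl gives the trisubstituted (4R)-4-geranyl-3-methylcyclopent-2-en-1-one F7. Copper-catalysed addition of 11 (CuBr·SMe2, THF, −40 °C) anti to geranyl and trapping of the enolate with 2 gives (3S,4R)-4-geranyl-3-methyl-3-homoprenyl-2-prenylcyclopentan-1-one F8, the same ketone as F1. Silylation under equilibrating conditions (Me3SiCl, NaI, Et3N, MeCN) gives the more substituted silyl enol ether and comes back to the route at 12.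

**Further compounds**

F1 | step 7 | (3S,4R)-4-geranyl-3-methyl-3-homoprenyl-2-prenylcyclopentan-1-one (C2 epimers) | CC(C)=CCC/C(C)=C/C[C@@H]1CC(=O)C(CC=C(C)C)[C@@]1(C)CCC=C(C)C
F2 | step 7 | (3S,4S)-4-geranyl-3-methyl-3-homoprenyl-2-prenylcyclohexan-1-one (C2 epimers) | CC(C)=CCC/C(C)=C/C[C@@H]1CCC(=O)C(CC=C(C)C)[C@@]1(C)CCC=C(C)C
F3 | step 7 | trimethyl{[(4R,5S)-4-geranyl-5-methyl-5-homoprenyl-6-prenylcyclohex-1-en-1-yl]oxy}silane | CC(C)=CCC/C(C)=C/C[C@@H]1CC=C(O[Si](C)(C)C)C(CC=C(C)C)[C@@]1(C)CCC=C(C)C
F4 | step 3 | racemic 3-ethoxy-5-geranyl-2-prenylcyclopent-2-en-1-one | CC(C)=CCC/C(C)=C/CC1CC(OCC)=C(CC=C(C)C)C1=O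
F5 | step 5 | 3-ethoxycyclopent-2-en-1-one | CCOC1=CC(=O)CC1
F6 | step 5 | (5R)-3-ethoxy-5-geranylcyclopent-2-en-1-one | CC(C)=CCC/C(C)=C/C[C@@H]1CC(OCC)=CC1=O
F7 | step 5 | (4R)-4-geranyl-3-methylcyclopent-2-en-1-one | CC(C)=CCC/C(C)=C/C[C@@H]1CC(=O)C=C1C
F8 | step 5 | (3S,4R)-4-geranyl-3-methyl-3-homoprenyl-2-prenylcyclopentan-1-one (C2 epimers; identical with F1) | CC(C)=CCC/C(C)=C/C[C@@H]1CC(=O)C(CC=C(C)C)[C@@]1(C)CCC=C(C)C
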